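**Retrosynthetic overview** (ring A = benzo ring of the tetralone, ring B = its ketone ring, ring C = benzoyl ring, ring D = pyranone)
- Last step: hydrogenolysis of three benzyl and two 4-methoxybenzyl ethers.
- Key disconnection: C4–C4a and C3–C4 of ring B, made in one rhodium-catalysed ortho C–H functionalisation/annulation of an aryl 1,3-diketone (ring A) with an aroyl sulfoxonium ylide (rings C and D); this sets both stereocentres.
- The ylide comes from a benzoic acid made by Vilsmeier formylation and Pinnick oxidation of a 5-(pyranonylmethyl)resorcinol diether; the diether comes from an sp2–sp3 Suzuki coupling of an aryl boronate (iridium C–H borylation) with a 6-(chloromethyl)pyranone.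
- The diketone comes from resorcinol (Nencki acetylation, benzylation, Claisen condensation); the pyranone from methyl acetoacetate and chloroacetyl chloride.
- Ring order: rings A and C are bought as resorcinol, ring D is closed in step 7, ring B last in step 12.

Assumption: the SMILES descriptors are absolute, i.e. (3R,4S) with 3-OH and 4-aroyl cis; the ligand of step 12 is defined as the antipode that gives this enantiomer.

**Step 1**
Reactants: 1 resorcinol (benzene-1,3-diol); 2 acetic acid
Product: 3 1-(2,4-dihydroxyphenyl)ethan-1-one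
Conditions: ZnCl2 (1.2 equiv), AcOH (solvent), 140 °C
Reagents that add atoms: none
Why: Nencki reaction (ZnCl2-mediated Friedel–Crafts acylation with the free acid), which acylates resorcinol para to one hydroxyl and ortho to the other.

**Step 2**
Reactants: 3 1-(2,4-dihydroxyphenyl)ethan-1-one
Product: 4 1-[2,4-bis(benzyloxy)phenyl]ethan-1-one
Conditions: BnBr (2.4 equiv), K2CO3 (3 equiv), DMF, 80 °C
Reagents that add atoms: benzyl bromide BrCc1ccccc1
Why: Williamson ether synthesis, with heating so that the hydrogen-bonded 2-hydroxyl is alkylated as well.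

**Step 3**
Reactants: 4 1-[2,4-bis(benzyloxy)phenyl]ethan-1-one; 5 ethyl acetate
Product: 6 1-[2,4-bis(benzyloxy)phenyl]butane-1,3-dione
Conditions: NaH (2.5 equiv), EtOAc (3 equiv), THF, 65 °C; then 1 M HCl
Reagents that add atoms: none
Why: crossed Claisen condensation of the methyl ketone enolate with ethyl acetate, driven by formation of the stable sodium diketonate.

**Step 4**
Reactants: 1 resorcinol
Product: 7 1,3-bis[(4-methoxybenzyl)oxy]benzene
Conditions: 4-MeOC6H4CH2Cl (2.3 equiv), K2CO3 (3 equiv), Bu4NI (5 mol %), DMF, 60 °C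
Reagents that add atoms: 4-methoxybenzyl chloride COc1ccc(CCl)cc1
Why: Williamson ether synthesis; the 4-methoxybenzyl group is chosen because each of its arene C–H bonds is ortho to a substituent and so stays untouched in step 5.

**Step 5**
Reactants: 7 1,3-bis[(4-methoxybenzyl)oxy]benzene
Product: 8 2-{3,5-bis[(4-methoxybenzyl)oxy]phenyl}-4,4,5,5-tetramethyl-1,3,2-dioxaborolane
Conditions: [Ir(OMe)(cod)]2 (1.5 mol %), 4,4'-di-tert-butyl-2,2'-bipyridine (3 mol %), B2pin2 (1.0 equiv), THF, 80 °C
Reagents that add atoms: bis(pinacolato)diboron CC1(C)OB(OC1(C)C)B1OC(C)(C)C(C)(C)O1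
Why: sterically controlled iridium-catalysed aromatic C–H borylation, which selects the only C–H bond flanked by two hydrogens (C5, meta to both ethers).

**Step 6**
Reactants: 9 methyl acetoacetate (methyl 3-oxobutanoate)
Product: 10 benzyl (E)-3-(benzyloxy)but-2-enoate
Conditions: BnOH (3 equiv), TsOH·H2O (3 mol %), PhMe, reflux, Dean–Stark (removal of MeOH and H2O)
Reagents that add atoms: benzyl alcohol OCc1ccccc1
Why: acid-catalysed transesterification and enol ether formation under azeotropic removal of methanol and water, giving the thermodynamically favoured E isomer (benzyloxy trans to the ester).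

**Step 7**
Reactants: 10 benzyl (E)-3-(benzyloxy)but-2-enoate; 11 chloroacetyl chloride
Product: 13 4-(benzyloxy)-6-(chloromethyl)-2H-pyran-2-one, via chloro keto ester 12 (not isolated)
Conditions: 10 (2.0 equiv), LiN(i-Pr)2 (2.0 equiv), THF, −78 °C; 11 (1.0 equiv), −78 to 0 °C; then 1 M HCl
Reagents that add atoms: none
Why: vinylogous Claisen acylation of the lithium dienolate at its γ-carbon, after which the second equivalent of dienolate deprotonates 12 and the ketone enolate oxygen closes ring D on the cis ester (6-exo-trig lactonisation, benzyl alcohol leaves).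

**Step 8**
Reactants: 8 2-{3,5-bis[(4-methoxybenzyl)oxy]phenyl}-4,4,5,5-tetramethyl-1,3,2-dioxaborolane; 13 4-(benzyloxy)-6-(chloromethyl)-2H-pyran-2-one
Product: 14 4-(benzyloxy)-6-{3,5-bis[(4-methoxybenzyl)oxy]benzyl}-2H-pyran-2-one
Conditions: Pd(PPh3)4 (5 mol %), K3PO4 (2 equiv), PhMe/H2O 10:1, 70 °C
Reagents that add atoms: none
Why: sp2–sp3 Suzuki–Miyaura coupling; the allylic-type C–Cl bond adds readily to zerovalent palladium and the resulting alkylpalladium has no β-hydrogen.

**Step 9**
Reactants: 14 4-(benzyloxy)-6-{3,5-bis[(4-methoxybenzyl)oxy]benzyl}-2H-pyran-2-one; 15 N,N-dimethylformamide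
Product: 16 2-{[4-(benzyloxy)-2-oxo-2H-pyran-6-yl]methyl}-4,6-bis[(4-methoxybenzyl)oxy]benzaldehyde
Conditions: POCl3 (1.3 equiv), DMF (5 equiv), CH2Cl2, 0 to 23 °C; then aq. NaOAc
Reagents that add atoms: water O
Why: Vilsmeier–Haack formylation at the arene position para to one ether and ortho to the other; the site between the two ethers is shielded and the alkoxypyranone is far less nucleophilic.

**Step 10**
Reactants: 16 2-{[4-(benzyloxy)-2-oxo-2H-pyran-6-yl]methyl}-4,6-bis[(4-methoxybenzyl)oxy]benzaldehyde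
Product: 17 2-{[4-(benzyloxy)-2-oxo-2H-pyran-6-yl]methyl}-4,6-bis[(4-methoxybenzyl)oxy]benzoic acid
Conditions: NaClO2 (3 equiv), NaH2PO4 (3 equiv), 2-methylbut-2-ene (10 equiv), t-BuOH/THF/H2O, 0 to 23 °C
Reagents that add atoms: sodium chlorite [Na+].[O-]Cl=O
Why: Pinnick oxidation, which converts hindered electron-rich aryl aldehydes to acids under buffered conditions while the alkene scavenger protects the arenes and the pyranone from hypochlorite.

**Step 11**
Reactants: 17 2-{[4-(benzyloxy)-2-oxo-2H-pyran-6-yl]methyl}-4,6-bis[(4-methoxybenzyl)oxy]benzoic acid; 18 trimethylsulfoxonium iodide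
Product: 20 1-(2-{[4-(benzyloxy)-2-oxo-2H-pyran-6-yl]methyl}-4,6-bis[(4-methoxybenzyl)oxy]phenyl)-2-[dimethyl(oxo)-λ6-sulfanylidene]ethan-1-one, via acid chloride 19 (not isolated)
Conditions: (a) Me2C=C(Cl)NMe2 (1.2 equiv), CH2Cl2, 0 to 23 °C; (b) 18 (3 equiv), KOt-Bu (3 equiv), THF, 65 °C, then 0 °C and slow addition of the solution from (a)
Reagents that add atoms: 1-chloro-N,N,2-trimethylprop-1-en-1-amine CC(C)=C(Cl)N(C)C (chlorine of 19 only)
Why: neutral acid chloride formation followed by C-acylation of dimethylsulfoxonium methylide (the Corey–Chaykovsky ylide), a second equivalent of which removes HCl to give the stable β-keto sulfoxonium ylide.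

**Step 12**
Reactants: 6 1-[2,4-bis(benzyloxy)phenyl]butane-1,3-dione; 20 1-(2-{[4-(benzyloxy)-2-oxo-2H-pyran-6-yl]methyl}-4,6-bis[(4-methoxybenzyl)oxy]phenyl)-2-[dimethyl(oxo)-λ6-sulfanylidene]ethan-1-one
Product: 21 (3R,4S)-6,8-bis(benzyloxy)-4-(2-{[4-(benzyloxy)-2-oxo-2H-pyran-6-yl]methyl}-4,6-bis[(4-methoxybenzyl)oxy]benzoyl)-3-hydroxy-3-methyl-3,4-dihydronaphthalen-1(2H)-one
Conditions: Rh(Cpx)(C2H4)2 (5 mol %; Cpx = cyclopentadienyl ligand fused to a 3,3'-dimethoxy-1,1'-binaphthyl backbone, of the handedness that delivers (3R,4S)-21), (PhCO2)2 (5 mol %), PivOH (0.5 equiv), CF3CH2OH/ClCH2CH2Cl 1:1, 30 °C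
Reagents that add atoms: none
Why: Proposed new method: the peroxide oxidises the monovalent rhodium precatalyst to a chiral trivalent rhodium dicarboxylate, which should metalate the only free ortho C–H bond of 6 (directed by the aryl ketone oxygen of the diketo tautomer, favoured in CF3CH2OH), take up 20 with loss of dimethyl sulfoxide to a rhodium carbene and undergo aryl migration to a six-membered rhodacycle that is a rhodium enolate of the hindered ketone; instead of the usual protodemetalation, this enolate is expected to add through a closed Zimmerman–Traxler-type transition state to the pendant methyl ketone, closing ring B in the chiral pocket and fixing R at C3, while S at C4 (aroyl cis to OH, hydrogen-bonded and thermodynamically preferred) follows from the chelated aldolate and the easy epimerisation of that centre, and the competing Knoevenagel closure onto the aryl ketone is blocked by its two ortho substituents; the closest known reactions are the rhodium-catalysed ortho C–H acylmethylation of arenes with sulfoxonium ylides and rhodium enolate aldol cascades, which have not been merged or made enantioselective in this way.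

**Step 13**
Reactants: 21 (3R,4S)-6,8-bis(benzyloxy)-4-(2-{[4-(benzyloxy)-2-oxo-2H-pyran-6-yl]methyl}-4,6-bis[(4-methoxybenzyl)oxy]benzoyl)-3-hydroxy-3-methyl-3,4-dihydronaphthalen-1(2H)-one
Product: 22 (3R,4S)-4-{2,4-dihydroxy-6-[(4-hydroxy-2-oxo-2H-pyran-6-yl)methyl]benzoyl}-3,6,8-trihydroxy-3-methyl-3,4-dihydronaphthalen-1(2H)-one (CNP0197349.1)
Conditions: H2 (1 atm), Pd(OH)2/C (20 wt %), EtOAc/MeOH 4:1, 23 °C, 2 h; filtration and neutral reversed-phase purification
Reagents that add atoms: none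
Why: catalytic hydrogenolysis removes all five benzyl-type ethers under neutral conditions, so the tertiary aldol is neither dehydrated nor cleaved and neither stereocentre is touched.

**Compound list**
1 | resorcinol (benzene-1,3-diol) | Oc1cccc(O)c1 | starting material
2 | acetic acid | CC(=O)O | starting material
3 | 1-(2,4-dihydroxyphenyl)ethan-1-one | CC(=O)c1ccc(O)cc1O | intermediate
4 | 1-[2,4-bis(benzyloxy)phenyl]ethan-1-one | CC(=O)c1ccc(OCc2ccccc2)cc1OCc1ccccc1 | intermediate
5 | ethyl acetate | CCOC(C)=O | starting material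
6 | 1-[2,4-bis(benzyloxy)phenyl]butane-1,3-dione | CC(=O)CC(=O)c1ccc(OCc2ccccc2)cc1OCc1ccccc1 | intermediate
7 | 1,3-bis[(4-methoxybenzyl)oxy]benzene | COc1ccc(COc2cccc(OCc3ccc(OC)cc3)c2)cc1 | intermediate
8 | 2-{3,5-bis[(4-methoxybenzyl)oxy]phenyl}-4,4,5,5-tetramethyl-1,3,2-dioxaborolane | COc1ccc(COc2cc(OCc3ccc(OC)cc3)cc(B3OC(C)(C)C(C)(C)O3)c2)cc1 | intermediate
9 | methyl acetoacetate (methyl 3-oxobutanoate) | COC(=O)CC(C)=O | starting material
10 | benzyl (E)-3-(benzyloxy)but-2-enoate | C/C(OCc1ccccc1)=C\C(=O)OCc1ccccc1 | intermediate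
11 | chloroacetyl chloride | ClCC(Cl)=O | starting material
12 | benzyl (E)-3-(benzyloxy)-6-chloro-5-oxohex-2-enoate (not isolated) | O=C(CCl)C/C(OCc1ccccc1)=C\C(=O)OCc1ccccc1 | intermediate
13 | 4-(benzyloxy)-6-(chloromethyl)-2H-pyran-2-one | O=c1cc(OCc2ccccc2)cc(CCl)o1 | intermediate
14 | 4-(benzyloxy)-6-{3,5-bis[(4-methoxybenzyl)oxy]benzyl}-2H-pyran-2-one | COc1ccc(COc2cc(Cc3cc(OCc4ccccc4)cc(=O)o3)cc(OCc3ccc(OC)cc3)c2)cc1 | intermediate
15 | N,N-dimethylformamide | CN(C)C=O | starting material
16 | 2-{[4-(benzyloxy)-2-oxo-2H-pyran-6-yl]methyl}-4,6-bis[(4-methoxybenzyl)oxy]benzaldehyde | O=Cc1c(OCc2ccc(OC)cc2)cc(OCc2ccc(OC)cc2)cc1Cc1cc(OCc2ccccc2)cc(=O)o1 | intermediate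
17 | 2-{[4-(benzyloxy)-2-oxo-2H-pyran-6-yl]methyl}-4,6-bis[(4-methoxybenzyl)oxy]benzoic acid | OC(=O)c1c(OCc2ccc(OC)cc2)cc(OCc2ccc(OC)cc2)cc1Cc1cc(OCc2ccccc2)cc(=O)o1 | intermediate
18 | trimethylsulfoxonium iodide | C[S+](C)(C)=O.[I-] | starting material
19 | 2-{[4-(benzyloxy)-2-oxo-2H-pyran-6-yl]methyl}-4,6-bis[(4-methoxybenzyl)oxy]benzoyl chloride (not isolated) | ClC(=O)c1c(OCc2ccc(OC)cc2)cc(OCc2ccc(OC)cc2)cc1Cc1cc(OCc2ccccc2)cc(=O)o1 | intermediate
20 | 1-(2-{[4-(benzyloxy)-2-oxo-2H-pyran-6-yl]methyl}-4,6-bis[(4-methoxybenzyl)oxy]phenyl)-2-[dimethyl(oxo)-λ6-sulfanylidene]ethan-1-one | CS(C)(=O)=CC(=O)c1c(OCc2ccc(OC)cc2)cc(OCc2ccc(OC)cc2)cc1Cc1cc(OCc2ccccc2)cc(=O)o1 | intermediate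
21 | (3R,4S)-6,8-bis(benzyloxy)-4-(2-{[4-(benzyloxy)-2-oxo-2H-pyran-6-yl]methyl}-4,6-bis[(4-methoxybenzyl)oxy]benzoyl)-3-hydroxy-3-methyl-3,4-dihydronaphthalen-1(2H)-one | C[C@@]1(O)CC(=O)c2c(OCc3ccccc3)cc(OCc3ccccc3)cc2[C@@H]1C(=O)c1c(OCc2ccc(OC)cc2)cc(OCc2ccc(OC)cc2)cc1Cc1cc(OCc2ccccc2)cc(=O)o1 | intermediate
22 | (3R,4S)-4-{2,4-dihydroxy-6-[(4-hydroxy-2-oxo-2H-pyran-6-yl)methyl]benzoyl}-3,6,8-trihydroxy-3-methyl-3,4-dihydronaphthalen-1(2H)-one | C[C@@]1(O)CC(=O)c2c(O)cc(O)cc2[C@@H]1C(=O)c1c(O)cc(O)cc1Cc1cc(O)cc(=O)o1 | target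

**Step count and risks**

Total step count: 13. Longest linear sequence: 8 steps (steps 4, 5, 8, 9, 10, 11, 12, 13; the branch through steps 6 and 7 is equally long).

Three steps most likely to fail:

Step 12 (the proposed new annulation). The rhodium enolate may be protonated before it adds to the ketone, the diketone may bind rhodium as a chelating diketonate, or the enantioselectivity may be low. Fallback with known chemistry, setting out from 6 and 20: the achiral reaction is run stepwise. Ketone-directed ortho C–H acylmethylation with [RhCl2(C5Me5)]2 (4 mol %), AgSbF6 (16 mol %) and NaOAc (0.3 equiv) in ClCH2CH2Cl at 60 °C gives, after protodemetalation, the open-chain triketone F6. A base-mediated intramolecular aldol addition (DBU 0.2 equiv, CH2Cl2, −20 °C) then closes ring B to the racemic cis-aldol F7. Preparative supercritical-fluid chromatography on a chiral stationary phase separates the (3R,4S)-enantiomer, which is 21, where the fallback comes back to the route.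

Step 7 (dienolate acylation and lactonisation). α- instead of γ-acylation, or attack of the dienolate on the chloromethyl ketone, may lower the yield. Fallback, setting out from methyl acetoacetate 9: thermal self-condensation (NaHCO3 cat., 200 °C) gives dehydroacetic acid F1, which is deacetylated in 90 % H2SO4 at 130 °C to 4-hydroxy-6-methyl-2H-pyran-2-one F2. O-Benzylation (BnBr, K2CO3, DMF) gives 4-(benzyloxy)-6-methyl-2H-pyran-2-one F3, and radical bromination (NBS, AIBN, PhCF3, 80 °C) gives 4-(benzyloxy)-6-(bromomethyl)-2H-pyran-2-one F4. F4 takes the place of 13 in the Suzuki coupling of step 8, so the fallback comes back to the route at 14.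

Step 11 (ylide formation). The basic, nucleophilic methylide may attack the pyranone or deprotonate the acidic aryl–CH2–pyranone position and cause C-acylation. Fallback, setting out from acid 17 (through acid chloride 19, made as in step 11a): the chloride is treated with Me3SiCHN2 (2.2 equiv) in MeCN/THF at 0 °C to give the α-diazoketone F5. F5 replaces 20 as the carbene source in step 12 (loss of dinitrogen in place of dimethyl sulfoxide), and the fallback comes back to the route at 21.

**Further compounds**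
F1 | step 7 | dehydroacetic acid (3-acetyl-4-hydroxy-6-methyl-2H-pyran-2-one) | CC(=O)c1c(O)cc(C)oc1=O
F2 | step 7 | 4-hydroxy-6-methyl-2H-pyran-2-one | Cc1cc(O)cc(=O)o1
F3 | step 7 | 4-(benzyloxy)-6-methyl-2H-pyran-2-one | Cc1cc(OCc2ccccc2)cc(=O)o1
F4 | step 7 | 4-(benzyloxy)-6-(bromomethyl)-2H-pyran-2-one | BrCc1cc(OCc2ccccc2)cc(=O)o1
F5 | step 11 | 2-diazo-1-(2-{[4-(benzyloxy)-2-oxo-2H-pyran-6-yl]methyl}-4,6-bis[(4-methoxybenzyl)oxy]phenyl)ethan-1-one | [N-]=[N+]=CC(=O)c1c(OCc2ccc(OC)cc2)cc(OCc2ccc(OC)cc2)cc1Cc1cc(OCc2ccccc2)cc(=O)o1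
F6 | step 12 | 1-{2,4-bis(benzyloxy)-6-[2-(2-{[4-(benzyloxy)-2-oxo-2H-pyran-6-yl]methyl}-4,6-bis[(4-methoxybenzyl)oxy]phenyl)-2-oxoethyl]phenyl}butane-1,3-dione | CC(=O)CC(=O)c1c(OCc2ccccc2)cc(OCc2ccccc2)cc1CC(=O)c1c(OCc2ccc(OC)cc2)cc(OCc2ccc(OC)cc2)cc1Cc1cc(OCc2ccccc2)cc(=O)o1
F7 | step 12 | racemic cis-aldol (1:1 mixture of 21 and its (3S,4R)-enantiomer) | C[C@@]1(O)CC(=O)c2c(OCc3ccccc3)cc(OCc3ccccc3)cc2[C@@H]1C(=O)c1c(OCc2ccc(OC)cc2)cc(OCc2ccc(OC)cc2)cc1Cc1cc(OCc2ccccc2)cc(=O)o1.C[C@]1(O)CC(=O)c2c(OCc3ccccc3)cc(OCc3ccccc3)cc2[C@H]1C(=O)c1c(OCc2ccc(OC)cc2)cc(OCc2ccc(OC)cc2)cc1Cc1cc(OCc2ccccc2)cc(=O)o1
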